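**Assumption:** Vismiaphenone D has no stereocentre and no stereogenic double bond, so the "single enantiomer" is the achiral compound itself. The one transient stereocentre (aldol 6) is made racemic and is erased in the next step.

## Retrosynthetic overview
1. Both prenyl groups come from allyl groups by a double cross metathesis in the last step. The allyl groups come from a double aromatic Claisen rearrangement of the 2,6-bis(allyl ether) of the benzophenone core.
2. The phloroglucinol ring is the only ring built. It arises by ring opening and intramolecular Claisen cyclisation of a 6-(aroylmethyl)-4-methoxy-2-pyrone, and the pyrone OMe becomes the 4-OMe.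
3. The key C–C bond is the future aryl–C(=O) bond. It is made by an intermolecular vinylogous aldol addition of the 4-methoxy-6-methyl-2-pyrone dienolate to 4-(methoxymethoxy)benzaldehyde, followed by oxidation.
4. Ring order: the 4-hydroxyphenyl ring and the pyrone are bought, and the pyrone is then transformed into the arene. Feedstocks are triacetic acid lactone, 4-hydroxybenzaldehyde, allyl bromide and 2-methylbut-2-ene.

## Route

**Step 1**
Reactants: 1 4-hydroxy-6-methyl-2H-pyran-2-one (triacetic acid lactone)
Product: 2 4-methoxy-6-methyl-2H-pyran-2-one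
Conditions: Me2SO4 (1.1 equiv), K2CO3 (1.5 equiv), acetone, reflux, 5 h
Reagents that add atoms: dimethyl sulfate, COS(=O)(=O)OC
Why: Williamson-type O-methylation of the acidic vinylogous acid with a hard electrophile gives the 4-methoxy-2-pyrone and fixes the future 4-OMe before the arene exists.

**Step 2**
Reactants: 3 4-hydroxybenzaldehyde
Product: 4 4-(methoxymethoxy)benzaldehyde
Conditions: MOMCl (1.2 equiv), K2CO3 (2 equiv), acetone, 0 °C to rt, 4 h
Reagents that add atoms: chloromethyl methyl ether, COCCl
Why: Williamson-type alkylation of the acidic phenol installs an acetal that survives strong base, oxidation and heat, and can be removed without hydrogenation.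

**Step 3 (key step)**
Reactants: 2 4-methoxy-6-methyl-2H-pyran-2-one; 4 4-(methoxymethoxy)benzaldehyde
Product: 6 (±)-6-{2-hydroxy-2-[4-(methoxymethoxy)phenyl]ethyl}-4-methoxy-2H-pyran-2-one, via lithium dienolate 5 (not isolated)
Conditions: LiHMDS (1.1 equiv, 1 M in THF), THF, −78 °C, 45 min; 4 (1.05 equiv), −78 °C, 1 h; AcOH (1.2 equiv) at −78 °C
Reagents that add atoms: none
Why: Intermolecular vinylogous aldol addition, in which reversible deprotonation gives the extended C6-methyl dienolate whose exocyclic carbon adds to the non-enolisable aldehyde, the cold acidic quench avoids E1cB dehydration, and the carbinol centre is formed racemic because step 4 erases it.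

**Step 4**
Reactants: 6 (±)-6-{2-hydroxy-2-[4-(methoxymethoxy)phenyl]ethyl}-4-methoxy-2H-pyran-2-one
Product: 7 4-methoxy-6-{2-[4-(methoxymethoxy)phenyl]-2-oxoethyl}-2H-pyran-2-one
Conditions: Dess–Martin periodinane (1.2 equiv), CH2Cl2, 0 °C to rt, 1 h
Reagents that add atoms: none
Why: Dess–Martin oxidation of the benzylic alcohol is near neutral, so the MOM acetal, the enol ether and the pyrone survive and no base-induced elimination occurs.

**Step 5**
Reactants: 7 4-methoxy-6-{2-[4-(methoxymethoxy)phenyl]-2-oxoethyl}-2H-pyran-2-one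
Product: 9 (2,6-dihydroxy-4-methoxyphenyl)[4-(methoxymethoxy)phenyl]methanone, via ring-opened methyl ester 8 (not isolated)
Conditions: Mg(OMe)2 (3 equiv, 7 wt% in MeOH), MeOH, reflux, 8 h; cold 1 M HCl to pH 3
Reagents that add atoms: none
Why: Methoxide opens the lactone to a magnesium 1,3-diketonate whose central carbon attacks the cis-disposed ester in an intramolecular Claisen (Dieckmann-type) condensation, with aromatisation as the driving force and with the enol ether and the poorly electrophilic aryl ketone suppressing the competing aldol mode.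

**Step 6**
Reactants: 9 (2,6-dihydroxy-4-methoxyphenyl)[4-(methoxymethoxy)phenyl]methanone
Product: 10 [4-methoxy-2,6-bis(prop-2-en-1-yloxy)phenyl][4-(methoxymethoxy)phenyl]methanone
Conditions: allyl bromide (3 equiv), K2CO3 (4 equiv), DMF, 60 °C, 12 h
Reagents that add atoms: allyl bromide, C=CCBr
Why: Williamson etherification in a dipolar aprotic solvent favours O- over C-alkylation, and the excess of a small reactive halide also alkylates the hydrogen-bonded phenol.

**Step 7**
Reactants: 10 [4-methoxy-2,6-bis(prop-2-en-1-yloxy)phenyl][4-(methoxymethoxy)phenyl]methanone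
Product: 12 [2,6-dihydroxy-4-methoxy-3,5-di(prop-2-en-1-yl)phenyl][4-(methoxymethoxy)phenyl]methanone, via mono-rearranged allyl ether 11 (not isolated)
Conditions: PhNEt2, 195 °C, Ar, sealed tube, 8 h
Reagents that add atoms: none
Why: Double aromatic Claisen rearrangement ([3,3]), where each allyl group can rearomatise only at the one H-bearing ortho carbon (C3 or C5) because the other ortho carbon carries the aroyl group, and the basic solvent protects the MOM acetal.

**Step 8**
Reactants: 12 [2,6-dihydroxy-4-methoxy-3,5-di(prop-2-en-1-yl)phenyl][4-(methoxymethoxy)phenyl]methanone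
Product: 13 [2,6-dihydroxy-4-methoxy-3,5-di(prop-2-en-1-yl)phenyl](4-hydroxyphenyl)methanone
Conditions: HCl (1.25 M in MeOH), 45 °C, 3 h
Reagents that add atoms: none
Why: Acid-catalysed transacetalisation removes the MOM group while only monosubstituted allyl groups are present, which do not cyclise onto the ortho phenols under these conditions as prenyl groups could.

**Step 9**
Reactants: 13 [2,6-dihydroxy-4-methoxy-3,5-di(prop-2-en-1-yl)phenyl](4-hydroxyphenyl)methanone
Product: 14 vismiaphenone D, [2,6-dihydroxy-4-methoxy-3,5-bis(3-methylbut-2-en-1-yl)phenyl](4-hydroxyphenyl)methanone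
Conditions: Grubbs II (2 × 5 mol%), 1,4-benzoquinone (10 mol%), 2-methylbut-2-ene/CH2Cl2 1:1, 40 °C, sealed tube, 16 h
Reagents that add atoms: 2-methylbut-2-ene, CC=C(C)C
Why: Olefin cross metathesis of both terminal alkenes with a large excess of the trisubstituted alkene turns allyl into prenyl with loss of propene, tolerates free phenols and the ketone, and creates no stereo-element.

## Compound list
1 | 4-hydroxy-6-methyl-2H-pyran-2-one | CC1=CC(O)=CC(=O)O1 | starting material
2 | 4-methoxy-6-methyl-2H-pyran-2-one | CC1=CC(OC)=CC(=O)O1 | intermediate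
3 | 4-hydroxybenzaldehyde | O=Cc1ccc(O)cc1 | starting material
4 | 4-(methoxymethoxy)benzaldehyde | COCOc1ccc(C=O)cc1 | intermediate
5 | lithium 4-methoxy-6-methylidene-6H-pyran-2-olate (dienolate of 2, not isolated) | [Li+].C=C1C=C(OC)C=C([O-])O1 | intermediate
6 | (±)-6-{2-hydroxy-2-[4-(methoxymethoxy)phenyl]ethyl}-4-methoxy-2H-pyran-2-one (racemate) | COCOc1ccc(C(O)CC2=CC(OC)=CC(=O)O2)cc1 | intermediate
7 | 4-methoxy-6-{2-[4-(methoxymethoxy)phenyl]-2-oxoethyl}-2H-pyran-2-one | COCOc1ccc(C(=O)CC2=CC(OC)=CC(=O)O2)cc1 | intermediate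
8 | methyl (2E)-3-methoxy-7-[4-(methoxymethoxy)phenyl]-5,7-dioxohept-2-enoate (present as magnesium diketonate, not isolated) | COC(=O)/C=C(/OC)CC(=O)CC(=O)c1ccc(OCOC)cc1 | intermediate
9 | (2,6-dihydroxy-4-methoxyphenyl)[4-(methoxymethoxy)phenyl]methanone | COCOc1ccc(C(=O)c2c(O)cc(OC)cc2O)cc1 | intermediate
10 | [4-methoxy-2,6-bis(prop-2-en-1-yloxy)phenyl][4-(methoxymethoxy)phenyl]methanone | COCOc1ccc(C(=O)c2c(OCC=C)cc(OC)cc2OCC=C)cc1 | intermediate
11 | [2-hydroxy-4-methoxy-3-(prop-2-en-1-yl)-6-(prop-2-en-1-yloxy)phenyl][4-(methoxymethoxy)phenyl]methanone (not isolated) | COCOc1ccc(C(=O)c2c(O)c(CC=C)c(OC)cc2OCC=C)cc1 | intermediate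
12 | [2,6-dihydroxy-4-methoxy-3,5-di(prop-2-en-1-yl)phenyl][4-(methoxymethoxy)phenyl]methanone | COCOc1ccc(C(=O)c2c(O)c(CC=C)c(OC)c(CC=C)c2O)cc1 | intermediate
13 | [2,6-dihydroxy-4-methoxy-3,5-di(prop-2-en-1-yl)phenyl](4-hydroxyphenyl)methanone | COc1c(CC=C)c(O)c(C(=O)c2ccc(O)cc2)c(O)c1CC=C | intermediate
14 | vismiaphenone D (achiral) | COc1c(CC=C(C)C)c(O)c(C(=O)c2ccc(O)cc2)c(O)c1CC=C(C)C | target

## Totals and risks
Total step count: 9. Longest linear sequence: 8 steps (1 → 2 → 6 → 7 → 9 → 10 → 12 → 13 → 14; the branch from 3 is equally long).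

The three steps most likely to fail are listed in route order. Step 5 is the riskiest.

**Step 3 (vinylogous aldol).**
- Risks: competing ring (C3) metalation, retro-aldol, or dehydration to the styrylpyrone.
- The fallback sets out from 2 and comes back at 7, replacing steps 3 and 4.
- Commercial methyl 4-hydroxybenzoate is protected (MOMCl, K2CO3, acetone) to methyl 4-(methoxymethoxy)benzoate F1.
- Compound 2 is treated with LiHMDS (2.2 equiv) at −78 °C, then with F1, and warmed to 0 °C.
- This is a crossed vinylogous Claisen condensation. The second equivalent of base deprotonates the more acidic product and drives the reaction.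
- Acidic work-up gives ketone 7 directly, so no dehydration-prone carbinol is ever formed.

**Step 5 (pyrone to arene).**
- Risks: ring opening without cyclisation, retro-Claisen loss of the aroyl group, or aldol-mode closure.
- The fallback sets out from 4 and comes back at 9.
- Commercial 5-methoxyresorcinol is treated with 3,4-dihydro-2H-pyran and PPTS to give 1-methoxy-3,5-bis(tetrahydro-2H-pyran-2-yloxy)benzene F2.
- F2 is lithiated with n-BuLi (THF, 0 °C) between the two acetal oxygens (directed ortho metalation) and added to aldehyde 4.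
- This gives [4-methoxy-2,6-bis(tetrahydro-2H-pyran-2-yloxy)phenyl][4-(methoxymethoxy)phenyl]methanol F3 as a diastereomer mixture of no consequence.
- Dess–Martin oxidation gives [4-methoxy-2,6-bis(tetrahydro-2H-pyran-2-yloxy)phenyl][4-(methoxymethoxy)phenyl]methanone F4.
- PPTS in MeOH at rt removes only the two far more labile THP acetals and leaves the aryl MOM ether, giving 9.

**Step 7 (double thermal Claisen rearrangement at 195 °C).**
- Risks: incomplete second rearrangement, dihydrobenzofuran formation, or MOM loss.
- The fallback sets out from 9 and comes back at 14, bypassing 10 to 13 and the metathesis.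
- 2-Methylbut-3-en-2-ol is converted (n-BuLi, Boc2O) into tert-butyl 2-methylbut-3-en-2-yl carbonate F5.
- Pd(PPh3)4-catalysed O-allylation of 9 with F5 (THF, 0 °C) gives the kinetic tertiary ethers, [4-methoxy-2,6-bis(2-methylbut-3-en-2-yloxy)phenyl][4-(methoxymethoxy)phenyl]methanone F6.
- These 1,1-dimethylallyl ethers rearrange already in refluxing toluene (110 °C) and deliver the prenyl groups directly.
- The product is [2,6-dihydroxy-4-methoxy-3,5-bis(3-methylbut-2-en-1-yl)phenyl][4-(methoxymethoxy)phenyl]methanone F7.
- Brief treatment with dilute methanolic HCl at rt, monitored closely to avoid chroman formation, gives 14.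

## Further compounds
F1 | step 3 | methyl 4-(methoxymethoxy)benzoate | COCOc1ccc(C(=O)OC)cc1
F2 | step 5 | 1-methoxy-3,5-bis(tetrahydro-2H-pyran-2-yloxy)benzene | COc1cc(OC2CCCCO2)cc(OC2CCCCO2)c1
F3 | step 5 | [4-methoxy-2,6-bis(tetrahydro-2H-pyran-2-yloxy)phenyl][4-(methoxymethoxy)phenyl]methanol | COCOc1ccc(C(O)c2c(OC3CCCCO3)cc(OC)cc2OC4CCCCO4)cc1
F4 | step 5 | [4-methoxy-2,6-bis(tetrahydro-2H-pyran-2-yloxy)phenyl][4-(methoxymethoxy)phenyl]methanone | COCOc1ccc(C(=O)c2c(OC3CCCCO3)cc(OC)cc2OC4CCCCO4)cc1
F5 | step 7 | tert-butyl 2-methylbut-3-en-2-yl carbonate | C=CC(C)(C)OC(=O)OC(C)(C)C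
F6 | step 7 | [4-methoxy-2,6-bis(2-methylbut-3-en-2-yloxy)phenyl][4-(methoxymethoxy)phenyl]methanone | COCOc1ccc(C(=O)c2c(OC(C)(C)C=C)cc(OC)cc2OC(C)(C)C=C)cc1
F7 | step 7 | [2,6-dihydroxy-4-methoxy-3,5-bis(3-methylbut-2-en-1-yl)phenyl][4-(methoxymethoxy)phenyl]methanone | COCOc1ccc(C(=O)c2c(O)c(CC=C(C)C)c(OC)c(CC=C(C)C)c2O)cc1
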